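## Analysis of the target

Compound 15 is a flavanone. Rings A and C form a chroman-4-one, ring B is a 4-hydroxyphenyl group at C2, ring A carries hydroxyls at C5 and C7, and C6 carries an (E)-3,7-dimethylocta-1,6-dienyl chain. There are two stereocentres, C2 (S) in ring C and C3'' (S) in the chain. They are seven bonds apart across ring A and cannot control each other, so each must be set or imported on its own.

C2 is β to the ketone and benzylic. Base opens ring C by a retro-oxa-Michael reaction, and faster once the 4'-hydroxyl is free, so a base-mediated step at the flavanone stage threatens the configuration. Acid threatens the chain: protonation of the electron-rich styrene or of the trisubstituted alkene can start a cation–olefin cyclisation that ends on a neighbouring phenol. C6 and C8 of ring A are activated by the same three oxygens, so the chain has to be directed to C6 by something other than the innate reactivity of the ring.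

The difficulty is therefore threefold: setting C2 catalytically, placing the chain unambiguously, and finishing without base and without strong acid. The strategy rests on the fact that ring C can be cut at O1–C2 and C3–C4. Ring A with C4, C4a, C8a and O1 is then a salicylaldehyde, and C2, C3 and ring B are a cinnamaldehyde. Their union carries one surplus formyl carbon at C3 and a C3=C4 alkene, both of which can be traded for the C4 ketone.

## Retrosynthetic reasoning

**15 from 14.** The last step frees the three phenols. Because 15 tolerates neither base nor hard Lewis acids, ring A is masked as two methoxymethyl ethers and ring B as a tert-butyl carbonate, all three of which leave in dilute methanolic acid at room temperature. Methyl ethers would need a hard Lewis acid that the diene would not survive. An ordinary hindered aryl ester would need alkoxide, which would open ring C.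

**14 from 12 and 13.** The C6–C1'' bond is cut. It is an aryl–alkenyl bond that a Heck reaction forms directly from the aryl bromide 12 and the commercial diene 13. The C3'' centre arrives unchanged from 13, and the E geometry follows from syn insertion and syn β-hydride elimination. The chain is attached late because its two alkenes would not survive the radical hydration that installs the C4 oxygen. The bromine has marked C6 since the first step, so no C6/C8 question arises. The forward reaction has to insert into a bromide flanked by two alkoxy groups and eliminate toward the benzylic hydrogen, not toward C3''–H.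

**12 from 11, 10 and 9.** No skeletal bond is formed here; the enal of 9 is translated into the ketone of 12. The ketone 12 comes from alcohol 11 by oxidation. Alcohol 11 comes from alkene 10 by a Markovnikov hydration through hydrogen-atom transfer, which places oxygen at the benzylic C4 (hydroboration would place it at C3). Alkene 10 comes from 9 by decarbonylation, which removes the surplus carbon. All three operations are neutral and leave C2 alone.

**9 from 5 and 8 (the key disconnection).** O1–C2 and C3–C4 are cut. Both fragments are simple aldehydes, and both bonds, ring C and the C2 centre arise in one catalytic step. The forward reaction is an iminium-catalysed oxa-Michael addition of the phenol of 5 to 8, followed by an enamine aldol closure and dehydration. Because 5 has one free hydroxyl only, para to bromine, ring C can close on one oxygen only.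

**5 from 4, 2 and 1.** The formyl C–C bond is cut ortho to the phenol of 4, whose two ortho positions are equivalent. The phenolic C–O bond of 4 is traced to a C–H bond of 2, the only one not flanked by a substituent, through borylation and oxidation. Compound 2 is the bis-acetal of the commercial diol 1. Bromine is placed first and the free oxygen last because bromination of a ready-made salicylaldehyde would be expected to go ortho to its free hydroxyl, which would end up as C8.

**8 from 7 and 6.** The Cα=Cβ bond is cut by a two-carbon Wittig homologation of aldehyde 7, which is the carbonate of the commercial phenol 6. The carbonate withdraws electrons like an ester and so keeps the enal electrophilic in the key step.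

## Alternatives that were turned down

Alternative 1: Ring C is cut at O1–C8a. The open-chain alcohol A1 carries the C2 carbinol, a bromide at C8a, the chain, and C4 as a silyl ether. Palladium-catalysed intramolecular C–O coupling would close it to the silyloxyflavan A2.
- For it: C2 is set beforehand by well-established carbonyl chemistry and is not a reacting centre in the ring closure, so its configuration is at least as secure as in the chosen route. There is no hot decarbonylation and no late coupling at a flanked bromide.
- Against it: A1 needs a ring A on which two halogen sites (C6 and C8a) are told apart, and two successive metal-catalysed couplings. The secondary benzylic alkoxide on palladium can undergo β-hydride elimination to a ketone with loss of the halide. The reaction needs strong base and heat with the diene already present. C4 enters as a second, unwanted stereocentre and still has to be desilylated and oxidised before the acetals are removed.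
- Comparison: the chosen route gives up the independent setting of C2. In return it forms ring C, two bonds and C2 in one step from two aldehydes that each take two or three steps.

Alternative 2: Ring C is cut at C2–C3. The diazoketone A3 would lose nitrogen at a chiral dirhodium tetracarboxylate, and the carbenoid would insert into a benzylic C–H bond of the 4-methoxybenzyl ether to give the flavanone A4.
- For it: it arrives directly at the ketone oxidation level, so the three redox steps of the chosen route are not needed. On redox economy it is stronger.
- Against it: the carbenoid has no donor group and is unselective. The ether oxygen sits where it can form a five-membered oxonium ylide, and a 1,2-shift of the benzyl group would then give a benzofuranone instead of the six-membered insertion product. Addition to the electron-rich anisyl ring is a further escape. Enantiocontrol of six-ring insertions by such carbenoids is uncertain. A3 has to be made from a doubly ortho-substituted benzoic acid derivative with hazardous diazoalkane chemistry. A4 carries three methyl ethers, whose cleavage needs a hard Lewis acid before the chain is attached, which leaves three free phenols for the coupling or forces reprotection.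
- Comparison: the chosen route pays three redox steps but uses a known catalytic asymmetric reaction class and protecting groups that can be removed at the end.

Alternative 3: Ring A is built last. Irradiation of the dihydropyranone diazoketone A5 would give a vinylketene by Wolff rearrangement (C8–C8a). This would add to the siloxyalkyne A6 by (2+2) cycloaddition, and cyclobutenone opening and 6π closure would form C5–C6, C7–C8 and C4a–C5, giving the bis-silyl ether A7.
- For it: the substitution pattern of ring A is written by the connectivity of the partners, so the C6/C8 question is answered more rigorously than by any aromatic substitution logic. The chain enters without a metal-catalysed coupling. The end game needs only fluoride. On regiocontrol and mildness of the last step it is stronger than the chosen route.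
- Against it: A5 needs an enantioselective dihydropyranone synthesis and a diazoketone installation, and A6 is a sensitive conjugated enynyl silyl ether that already carries the chain stereocentre. Light can isomerise the E-alkene of A6 and dimerise the enone of A5. The cascade has to run on a vinylketene that bears a ring oxygen and a stereocentre, for which the outcome is hard to predict.
- Comparison: the chosen route reaches its key precursors in three and two steps from commercial materials and fixes the regiochemistry with a bromine placed in the first intermediate.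

Key step: step 6

Assumption: the sense of induction in step 6 is assigned from the usual shielding model of diarylprolinol silyl ethers (attack anti to the diphenyl(silyloxy)methyl group of the E,s-trans iminium ion); should it turn out opposite, the (R)-catalyst, equally available, is used.

## Route

Step 1
Reactants: 1 2-bromobenzene-1,3-diol (2-bromoresorcinol)
Product: 2 2-bromo-1,3-bis(methoxymethoxy)benzene
Conditions: MOMCl, i-Pr2NEt, CH2Cl2, 0 °C to rt
Reagents that add atoms: chloromethyl methyl ether, COCCl
Why: O-alkylation of both phenols to the methoxymethyl acetals; these are inert to the later organometallic, radical and oxidative steps, small enough not to block coupling at the flanked bromide, and removable with dilute acid.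

Step 2
Reactants: 2 2-bromo-1,3-bis(methoxymethoxy)benzene
Product: 4 4-bromo-3,5-bis(methoxymethoxy)phenol, via pinacol arylboronate 3 (not isolated)
Conditions: [Ir(OMe)(cod)]2 (cat.), 4,4'-di-tert-butyl-2,2'-bipyridine (cat.), B2pin2, THF, 80 °C; then 30% aq. H2O2, NaOH (cat.), 0 °C
Reagents that add atoms: hydrogen peroxide, OO; bis(pinacolato)diboron, CC1(C)OB(OC1(C)C)B1OC(C)(C)C(C)(C)O1 (for intermediate 3 only)
Why: Sterically controlled iridium-catalysed C–H borylation should take place at the only C–H bond without an ortho substituent and leave the C–Br bond alone; oxidation of the C–B bond then gives the phenol at the same carbon, so the hydroxyl is para to bromine by construction.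

Step 3
Reactants: 4 4-bromo-3,5-bis(methoxymethoxy)phenol
Product: 5 3-bromo-6-hydroxy-2,4-bis(methoxymethoxy)benzaldehyde
Conditions: MgCl2, Et3N, (CH2O)n, MeCN, reflux
Reagents that add atoms: paraformaldehyde (formaldehyde), C=O
Why: Magnesium-mediated ortho-formylation of a phenol (Casnati–Skattebøl reaction): the magnesium phenoxide delivers formaldehyde to the ortho carbon and a second formaldehyde oxidises the benzylic alkoxide; the two ortho positions of 4 are equivalent and the product is deactivated toward a second formylation.

Step 4
Reactants: 6 4-hydroxybenzaldehyde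
Product: 7 tert-butyl (4-formylphenyl) carbonate
Conditions: Boc2O, DMAP (cat.), MeCN, rt
Reagents that add atoms: di-tert-butyl dicarbonate, CC(C)(C)OC(=O)OC(=O)OC(C)(C)C
Why: DMAP-catalysed O-acylation of the phenol; the carbonate is electron-withdrawing, does not acylate a hindered secondary amine, and is acid-labile like the acetals of ring A.

Step 5
Reactants: 7 tert-butyl (4-formylphenyl) carbonate
Product: 8 tert-butyl {4-[(1E)-3-oxoprop-1-en-1-yl]phenyl} carbonate
Conditions: Ph3P=CHCHO (1.05 equiv), toluene, 80 °C
Reagents that add atoms: (triphenylphosphoranylidene)acetaldehyde, O=CC=P(c1ccccc1)(c1ccccc1)c1ccccc1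
Why: Wittig reaction with a stabilised ylide should give the E-enal; near-stoichiometric ylide limits a second homologation.

Step 6
Reactants: 5 3-bromo-6-hydroxy-2,4-bis(methoxymethoxy)benzaldehyde; 8 tert-butyl {4-[(1E)-3-oxoprop-1-en-1-yl]phenyl} carbonate
Product: 9 tert-butyl {4-[(2R)-6-bromo-3-formyl-5,7-bis(methoxymethoxy)-2H-chromen-2-yl]phenyl} carbonate
Conditions: (S)-2-[diphenyl(trimethylsilyloxy)methyl]pyrrolidine (20 mol%), 2-nitrobenzoic acid (20 mol%), 4 Å MS, toluene, 0 °C to rt
Reagents that add atoms: none
Why: The secondary amine condenses with enal 8 to an E,s-trans iminium ion (acid co-catalyst), to whose β-carbon the phenol of 5 adds reversibly (oxa-Michael, O1–C2); the enamine so formed attacks the neighbouring aryl aldehyde (C3–C4), and loss of water followed by hydrolysis releases 9 and the amine, the intermediates remaining catalyst-bound throughout. The closest known reaction type is the diarylprolinol silyl ether catalysed domino oxa-Michael–aldol condensation of salicylaldehydes with cinnamaldehydes to 2-aryl-2H-chromene-3-carbaldehydes. Ring C closes in the aldol step as a 6-(enolexo)-exo-trig cyclisation. C2 is controlled by the catalyst: the diphenyl(trimethylsilyloxy)methyl group covers the Re face of the β-carbon, so oxygen enters on the Si face, which corresponds to (2R)-9 and to the spatial arrangement of (2S)-15. The dehydration is irreversible and drains the favoured oxa-Michael adduct from the equilibrium, so the selectivity of the reversible first step is kept. Regioselectivity needs no control because 5 has one free hydroxyl only, ortho to the formyl group and para to bromine. The carbonate on ring B keeps the iminium ion electrophilic and makes the C2–O bond of 9 less prone to ionise.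

Step 7
Reactants: 9 tert-butyl {4-[(2R)-6-bromo-3-formyl-5,7-bis(methoxymethoxy)-2H-chromen-2-yl]phenyl} carbonate
Product: 10 tert-butyl {4-[(2S)-6-bromo-5,7-bis(methoxymethoxy)-2H-chromen-2-yl]phenyl} carbonate
Conditions: RhCl(PPh3)3 (1.1 equiv), toluene, 100–110 °C
Reagents that add atoms: none
Why: Tsuji–Wilkinson decarbonylation: the formyl C–H bond adds to monovalent rhodium, CO migrates to the metal and C–H reductive elimination leaves the alkene in place; C2 is not a reacting centre and its descriptor changes from R to S only because C3 loses CIP priority. The hindered, electron-rich C–Br bond is not expected to add to rhodium under these conditions.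

Step 8
Reactants: 10 tert-butyl {4-[(2S)-6-bromo-5,7-bis(methoxymethoxy)-2H-chromen-2-yl]phenyl} carbonate
Product: 11 tert-butyl {4-[(2S)-6-bromo-4-hydroxy-5,7-bis(methoxymethoxy)chroman-2-yl]phenyl} carbonate (both C4 epimers)
Conditions: Co(acac)2 (20 mol%), PhSiH3, O2 (1 atm), THF, rt
Reagents that add atoms: dioxygen, O=O
Why: Mukaiyama hydration: a cobalt hydride transfers a hydrogen atom to C3 and gives the C4 benzylic radical stabilised by ring A, which is trapped by O2 and reduced to the alcohol, so oxygen should go to C4 (hydroboration would put it at C3). C4 forms as an epimer mixture that is removed in step 9, C2 is untouched, and any ketone 12 formed directly is carried along.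

Step 9
Reactants: 11 tert-butyl {4-[(2S)-6-bromo-4-hydroxy-5,7-bis(methoxymethoxy)chroman-2-yl]phenyl} carbonate
Product: 12 tert-butyl {4-[(2S)-6-bromo-5,7-bis(methoxymethoxy)-4-oxochroman-2-yl]phenyl} carbonate
Conditions: Dess–Martin periodinane, pyridine, CH2Cl2, 0 °C to rt
Reagents that add atoms: none
Why: Dess–Martin oxidation of the secondary benzylic alcohol converges both epimers on the ketone; the pyridine buffer keeps the easily ionised alcohol from acid and the medium is never basic enough to open ring C.

Step 10
Reactants: 12 tert-butyl {4-[(2S)-6-bromo-5,7-bis(methoxymethoxy)-4-oxochroman-2-yl]phenyl} carbonate; 13 (3S)-3,7-dimethylocta-1,6-diene ((S)-β-citronellene)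
Product: 14 tert-butyl {4-[(2S)-6-[(1E,3S)-3,7-dimethylocta-1,6-dien-1-yl]-5,7-bis(methoxymethoxy)-4-oxochroman-2-yl]phenyl} carbonate
Conditions: Pd2(dba)3 (2.5 mol%), [HP(t-Bu)3]BF4 (10 mol%), Cy2NMe, 13 (3 equiv), 1,4-dioxane, 70 °C
Reagents that add atoms: none
Why: Heck reaction: the aryl bromide adds to zerovalent palladium bearing P(t-Bu)3, the terminal alkene inserts with aryl at its unsubstituted carbon, and syn β-hydride elimination toward the benzylic hydrogen should give the conjugated E-alkene; the allylic stereocentre of 13 is not a reacting centre. A tertiary amine in an aprotic solvent is too weak a base to enolise the ketone to an extent that would open ring C.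

Step 11
Reactants: 14 tert-butyl {4-[(2S)-6-[(1E,3S)-3,7-dimethylocta-1,6-dien-1-yl]-5,7-bis(methoxymethoxy)-4-oxochroman-2-yl]phenyl} carbonate
Product: 15 (2S)-6-[(1E,3S)-3,7-dimethylocta-1,6-dien-1-yl]-5,7-dihydroxy-2-(4-hydroxyphenyl)-2,3-dihydro-4H-chromen-4-one
Conditions: 1–2 M HCl in MeOH–THF, 0 °C to rt
Reagents that add atoms: none
Why: Acid-catalysed acetal exchange with methanol removes both methoxymethyl ethers and acidolysis removes the tert-butyl carbonate in one operation; the flavanone is configurationally stable to dilute acid, and low temperature and dilution are chosen to spare the two alkenes.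

## Compound list

1 | 2-bromobenzene-1,3-diol | Oc1cccc(O)c1Br | starting material
2 | 2-bromo-1,3-bis(methoxymethoxy)benzene | COCOc1cccc(OCOC)c1Br | intermediate
3 | 2-[4-bromo-3,5-bis(methoxymethoxy)phenyl]-4,4,5,5-tetramethyl-1,3,2-dioxaborolane | COCOc1cc(B2OC(C)(C)C(C)(C)O2)cc(OCOC)c1Br | intermediate (not isolated)
4 | 4-bromo-3,5-bis(methoxymethoxy)phenol | COCOc1cc(O)cc(OCOC)c1Br | intermediate
5 | 3-bromo-6-hydroxy-2,4-bis(methoxymethoxy)benzaldehyde | O=Cc1c(O)cc(OCOC)c(Br)c1OCOC | intermediate
6 | 4-hydroxybenzaldehyde | O=Cc1ccc(O)cc1 | starting material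
7 | tert-butyl (4-formylphenyl) carbonate | O=Cc1ccc(OC(=O)OC(C)(C)C)cc1 | intermediate
8 | tert-butyl {4-[(1E)-3-oxoprop-1-en-1-yl]phenyl} carbonate | O=C/C=C/c1ccc(OC(=O)OC(C)(C)C)cc1 | intermediate
9 | tert-butyl {4-[(2R)-6-bromo-3-formyl-5,7-bis(methoxymethoxy)-2H-chromen-2-yl]phenyl} carbonate | COCOc1cc2c(c(OCOC)c1Br)C=C(C=O)[C@@H](c1ccc(OC(=O)OC(C)(C)C)cc1)O2 | intermediate
10 | tert-butyl {4-[(2S)-6-bromo-5,7-bis(methoxymethoxy)-2H-chromen-2-yl]phenyl} carbonate | COCOc1cc2c(c(OCOC)c1Br)C=C[C@@H](c1ccc(OC(=O)OC(C)(C)C)cc1)O2 | intermediate
11 | tert-butyl {4-[(2S)-6-bromo-4-hydroxy-5,7-bis(methoxymethoxy)chroman-2-yl]phenyl} carbonate (C4 epimers) | COCOc1cc2c(c(OCOC)c1Br)C(O)C[C@@H](c1ccc(OC(=O)OC(C)(C)C)cc1)O2 | intermediate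
12 | tert-butyl {4-[(2S)-6-bromo-5,7-bis(methoxymethoxy)-4-oxochroman-2-yl]phenyl} carbonate | COCOc1cc2c(c(OCOC)c1Br)C(=O)C[C@@H](c1ccc(OC(=O)OC(C)(C)C)cc1)O2 | intermediate
13 | (3S)-3,7-dimethylocta-1,6-diene | CC(C)=CCC[C@H](C)C=C | starting material
14 | tert-butyl {4-[(2S)-6-[(1E,3S)-3,7-dimethylocta-1,6-dien-1-yl]-5,7-bis(methoxymethoxy)-4-oxochroman-2-yl]phenyl} carbonate | CC(C)=CCC[C@H](C)/C=C/c1c(OCOC)cc2c(c1OCOC)C(=O)C[C@@H](c1ccc(OC(=O)OC(C)(C)C)cc1)O2 | intermediate
15 | (2S)-6-[(1E,3S)-3,7-dimethylocta-1,6-dien-1-yl]-5,7-dihydroxy-2-(4-hydroxyphenyl)-2,3-dihydro-4H-chromen-4-one | CC(C)=CCC[C@H](C)/C=C/c1c(O)cc2c(c1O)C(=O)C[C@@H](c1ccc(O)cc1)O2 | target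

## Step count and least certain steps

Total: 11 steps. Longest linear sequence: 9 steps (steps 1, 2, 3, 6, 7, 8, 9, 10, 11 from compound 1); the branch from compound 6 joins at step 6.

**Step 6 (key step).**
- Risk: the salicylaldehyde is electron-rich and substituted on both sides of the formyl group, so the aldol closure may be slow. A slow closure gives the uncatalysed or reversible oxa-Michael pathway time to lower the enantiomeric purity. The acid co-catalyst may also erode C2 in the product by reversible ring opening.
- Fallback, from 5 to 12: addition of MeMgBr to the aldehyde of 5 should give 1-[3-bromo-6-hydroxy-2,4-bis(methoxymethoxy)phenyl]ethan-1-ol F1. Oxidation with MnO2 should give 1-[3-bromo-6-hydroxy-2,4-bis(methoxymethoxy)phenyl]ethan-1-one F2. Condensation with N,N-dimethylformamide dimethyl acetal should give the enaminone (2E)-1-[3-bromo-6-hydroxy-2,4-bis(methoxymethoxy)phenyl]-3-(dimethylamino)prop-2-en-1-one F3, which should close on warming with silica or acetic acid to 6-bromo-5,7-bis(methoxymethoxy)-4H-chromen-4-one F4. Enantioselective conjugate addition of {4-[(tert-butoxycarbonyl)oxy]phenyl}boronic acid F5, catalysed by Pd(OCOCF3)2 and the enantiomer of a tert-butyl pyridine-oxazoline ligand that gives the (2S) product, would then deliver 12 directly. The route is rejoined at 12 and steps 7 to 9 fall away.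

**Step 10.**
- Risk: oxidative addition into the bromide flanked by two alkoxy groups may be slow. β-Hydride elimination may go toward C3''–H instead of the benzylic hydrogen, or palladium hydride may re-add and walk along the chain; either would give alkene isomers and destroy the C3'' centre. Prolonged heating with amine may also let ring C open and close.
- Fallback, from 11 to 14: the coupling partner is changed and the coupling is moved ahead of the oxidation. (S)-Citronellal F8 would be converted in one flask, through its enol nonaflate (3S)-3,7-dimethylocta-1,6-dien-1-yl nonafluorobutanesulfonate F9 (nonafluorobutanesulfonyl fluoride, phosphazene base), into (3S)-3,7-dimethyloct-6-en-1-yne F10. Hydroboration with pinacolborane catalysed by Cp2ZrHCl should give 2-[(1E,3S)-3,7-dimethylocta-1,6-dien-1-yl]-4,4,5,5-tetramethyl-1,3,2-dioxaborolane F11. Suzuki–Miyaura coupling with 11 (Pd(OAc)2, SPhos, CsF, THF, 50 °C) should give tert-butyl {4-[(2S)-6-[(1E,3S)-3,7-dimethylocta-1,6-dien-1-yl]-4-hydroxy-5,7-bis(methoxymethoxy)chroman-2-yl]phenyl} carbonate F12. The oxidation of step 9 applied to F12 then gives 14.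

**Step 7.**
- Risk: at the temperature needed for CO extrusion from the α-substituted enal, the 2H-chromene may undergo reversible electrocyclic ring opening, which would erode C2. Extrusion may also stall at the acyl rhodium stage.
- Fallback, from 9 to 11: the alkene is saturated before the carbon is removed. Conjugate reduction of 9 (Hantzsch ester, catalytic dibenzylammonium trifluoroacetate) should give tert-butyl {4-[(2S)-6-bromo-3-formyl-5,7-bis(methoxymethoxy)chroman-2-yl]phenyl} carbonate F6. Decarbonylation with RhCl(PPh3)3 should give the flavan tert-butyl {4-[(2S)-6-bromo-5,7-bis(methoxymethoxy)chroman-2-yl]phenyl} carbonate F7, in which C2 is an ordinary benzylic ether that cannot open electrocyclically. Hydride abstraction at C4 with DDQ in wet CH2Cl2, favoured by the three oxygens of ring A, should give 11.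

**Step 11.**
- Risk: protonation of the styrene or of the trisubstituted alkene may start a cyclisation onto a freed phenol or an addition of methanol. The carbonate may be cleaved more slowly than the acetals, which would prolong the exposure to acid.
- Fallback, from 12 to 15: acid is used before any alkene is present. The conditions of step 11 applied to 12 should give (2S)-6-bromo-5,7-dihydroxy-2-(4-hydroxyphenyl)chroman-4-one F13. TBSCl and imidazole should silylate the 7- and 4'-hydroxyls and leave the chelated 5-hydroxyl, giving (2S)-6-bromo-7-[(tert-butyldimethylsilyl)oxy]-2-{4-[(tert-butyldimethylsilyl)oxy]phenyl}-5-hydroxychroman-4-one F14. The Heck reaction of step 10 with 13 should give (2S)-7-[(tert-butyldimethylsilyl)oxy]-2-{4-[(tert-butyldimethylsilyl)oxy]phenyl}-6-[(1E,3S)-3,7-dimethylocta-1,6-dien-1-yl]-5-hydroxychroman-4-one F15. HF·pyridine in THF at 0 °C would then free 15. The price is a more hindered coupling.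

## Further compounds

F1 | step 6 | 1-[3-bromo-6-hydroxy-2,4-bis(methoxymethoxy)phenyl]ethan-1-ol | CC(O)c1c(O)cc(OCOC)c(Br)c1OCOC
F2 | step 6 | 1-[3-bromo-6-hydroxy-2,4-bis(methoxymethoxy)phenyl]ethan-1-one | CC(=O)c1c(O)cc(OCOC)c(Br)c1OCOC
F3 | step 6 | (2E)-1-[3-bromo-6-hydroxy-2,4-bis(methoxymethoxy)phenyl]-3-(dimethylamino)prop-2-en-1-one | CN(C)/C=C/C(=O)c1c(O)cc(OCOC)c(Br)c1OCOC
F4 | step 6 | 6-bromo-5,7-bis(methoxymethoxy)-4H-chromen-4-one | COCOc1cc2occc(=O)c2c(OCOC)c1Br
F5 | step 6 | {4-[(tert-butoxycarbonyl)oxy]phenyl}boronic acid | CC(C)(C)OC(=O)Oc1ccc(B(O)O)cc1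
F6 | step 7 | tert-butyl {4-[(2S)-6-bromo-3-formyl-5,7-bis(methoxymethoxy)chroman-2-yl]phenyl} carbonate (C3 epimers) | COCOc1cc2c(c(OCOC)c1Br)CC(C=O)[C@@H](c1ccc(OC(=O)OC(C)(C)C)cc1)O2
F7 | step 7 | tert-butyl {4-[(2S)-6-bromo-5,7-bis(methoxymethoxy)chroman-2-yl]phenyl} carbonate | COCOc1cc2c(c(OCOC)c1Br)CC[C@@H](c1ccc(OC(=O)OC(C)(C)C)cc1)O2
F8 | step 10 | (3S)-3,7-dimethyloct-6-enal ((S)-citronellal) | CC(C)=CCC[C@H](C)CC=O
F9 | step 10 | (3S)-3,7-dimethylocta-1,6-dien-1-yl nonafluorobutanesulfonate (E/Z) | CC(C)=CCC[C@H](C)C=COS(=O)(=O)C(F)(F)C(F)(F)C(F)(F)C(F)(F)F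
F10 | step 10 | (3S)-3,7-dimethyloct-6-en-1-yne | CC(C)=CCC[C@H](C)C#C
F11 | step 10 | 2-[(1E,3S)-3,7-dimethylocta-1,6-dien-1-yl]-4,4,5,5-tetramethyl-1,3,2-dioxaborolane | CC(C)=CCC[C@H](C)/C=C/B1OC(C)(C)C(C)(C)O1
F12 | step 10 | tert-butyl {4-[(2S)-6-[(1E,3S)-3,7-dimethylocta-1,6-dien-1-yl]-4-hydroxy-5,7-bis(methoxymethoxy)chroman-2-yl]phenyl} carbonate (C4 epimers) | CC(C)=CCC[C@H](C)/C=C/c1c(OCOC)cc2c(c1OCOC)C(O)C[C@@H](c1ccc(OC(=O)OC(C)(C)C)cc1)O2
F13 | step 11 | (2S)-6-bromo-5,7-dihydroxy-2-(4-hydroxyphenyl)chroman-4-one | Oc1cc2c(c(O)c1Br)C(=O)C[C@@H](c1ccc(O)cc1)O2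
F14 | step 11 | (2S)-6-bromo-7-[(tert-butyldimethylsilyl)oxy]-2-{4-[(tert-butyldimethylsilyl)oxy]phenyl}-5-hydroxychroman-4-one | CC(C)(C)[Si](C)(C)Oc1cc2c(c(O)c1Br)C(=O)C[C@@H](c1ccc(O[Si](C)(C)C(C)(C)C)cc1)O2
F15 | step 11 | (2S)-7-[(tert-butyldimethylsilyl)oxy]-2-{4-[(tert-butyldimethylsilyl)oxy]phenyl}-6-[(1E,3S)-3,7-dimethylocta-1,6-dien-1-yl]-5-hydroxychroman-4-one | CC(C)=CCC[C@H](C)/C=C/c1c(O[Si](C)(C)C(C)(C)C)cc2c(c1O)C(=O)C[C@@H](c1ccc(O[Si](C)(C)C(C)(C)C)cc1)O2
A1 | alternative 1 | (1S)-3-{6-bromo-3-[(1E,3S)-3,7-dimethylocta-1,6-dien-1-yl]-2,4-bis(methoxymethoxy)phenyl}-3-[(tert-butyldimethylsilyl)oxy]-1-[4-(methoxymethoxy)phenyl]propan-1-ol | CC(C)=CCC[C@H](C)/C=C/c1c(OCOC)cc(Br)c(c1OCOC)C(O[Si](C)(C)C(C)(C)C)C[C@@H](c1ccc(OCOC)cc1)O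
A2 | alternative 1 | (2S)-4-[(tert-butyldimethylsilyl)oxy]-6-[(1E,3S)-3,7-dimethylocta-1,6-dien-1-yl]-5,7-bis(methoxymethoxy)-2-[4-(methoxymethoxy)phenyl]chromane | CC(C)=CCC[C@H](C)/C=C/c1c(OCOC)cc2c(c1OCOC)C(O[Si](C)(C)C(C)(C)C)C[C@@H](c1ccc(OCOC)cc1)O2
A3 | alternative 2 | 1-{3-bromo-2,4-dimethoxy-6-[(4-methoxybenzyl)oxy]phenyl}-2-diazoethan-1-one | COc1ccc(COc2cc(OC)c(Br)c(OC)c2C(=O)C=[N+]=[N-])cc1
A4 | alternative 2 | (2S)-6-bromo-5,7-dimethoxy-2-(4-methoxyphenyl)chroman-4-one | COc1cc2c(c(OC)c1Br)C(=O)C[C@@H](c1ccc(OC)cc1)O2
A5 | alternative 3 | (2S)-2-{4-[(tert-butyldimethylsilyl)oxy]phenyl}-6-(diazoacetyl)-2,3-dihydro-4H-pyran-4-one | [N-]=[N+]=CC(=O)C1=CC(=O)C[C@@H](c2ccc(O[Si](C)(C)C(C)(C)C)cc2)O1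
A6 | alternative 3 | {[(3E,5S)-5,9-dimethyldeca-3,8-dien-1-yn-1-yl]oxy}tri(propan-2-yl)silane | CC(C)=CCC[C@H](C)/C=C/C#CO[Si](C(C)C)(C(C)C)C(C)C
A7 | alternative 3 | (2S)-2-{4-[(tert-butyldimethylsilyl)oxy]phenyl}-6-[(1E,3S)-3,7-dimethylocta-1,6-dien-1-yl]-5-hydroxy-7-[(triisopropylsilyl)oxy]chroman-4-one | CC(C)=CCC[C@H](C)/C=C/c1c(O[Si](C(C)C)(C(C)C)C(C)C)cc2c(c1O)C(=O)C[C@@H](c1ccc(O[Si](C)(C)C(C)(C)C)cc1)O2
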